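**Strategy.** The quinone ring (C1=O, C2 indolyl, C3 OMe, C4=O, C5 indolyl, C6 prenyl) is traced back to the para-unsubstituted phenol 16, whose benzene ring is cut at C3–C4 and C5–C6. The key step exploits the vinylogous ester C3(OMe)=C2–C1=O of that ring. The enolate of an N-protected 3-acetylindole (methyl carbon = C4, carbonyl carbon = C5) displaces methanethiolate at C3 of the α-oxo ketene O,S-acetal 10 (C3, C2, C1, C6). The C6 methylene then condenses onto the C5 carbonyl. One operation thus forms both bonds and the fully substituted arene; the C4 oxygen is added last by para-oxidation of the phenol.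

Key step: step 7

Remark on the chemistry: 10 is carried as an E/Z mixture at the acetal double bond; both isomers converge in step 7, where that double bond is re-formed after the displacement.

Step 1
Reactants: 1 2-(1H-indol-3-yl)acetic acid
Product: 3 N-methoxy-N-methyl-2-(1H-indol-3-yl)acetamide, via acyl imidazolide 2 (not isolated)
Conditions: CDI, THF, rt; then MeNH(OMe)·HCl, rt
Reagents that add atoms: N,O-dimethylhydroxylamine hydrochloride (CNOC.Cl); 1,1'-carbonyldiimidazole (O=C(n1ccnc1)n1ccnc1; its imidazole stays only in intermediate 2)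
Why: CDI activates the acid as the acyl imidazolide, which the hydroxylamine should aminolyse to the Weinreb amide (amide coupling via an acyl imidazole).

Step 2
Reactants: 3 N-methoxy-N-methyl-2-(1H-indol-3-yl)acetamide
Product: 4 N-methoxy-N-methyl-2-[1-(phenylsulfonyl)-1H-indol-3-yl]acetamide
Conditions: PhSO2Cl, 50% aq. NaOH, Bu4NHSO4 (cat.), CH2Cl2, 0 °C → rt
Reagents that add atoms: benzenesulfonyl chloride (O=S(=O)(Cl)c1ccccc1)
Why: The indole N–H is the only site acidic enough under phase-transfer conditions, so N-sulfonylation (sulfonamide formation) should mask it for the later enolate chemistry.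

Step 3
Reactants: 4 N-methoxy-N-methyl-2-[1-(phenylsulfonyl)-1H-indol-3-yl]acetamide; 5 5-bromo-2-methylpent-2-ene
Product: 7 6-methyl-1-[1-(phenylsulfonyl)-1H-indol-3-yl]hept-5-en-2-one, via homoprenylmagnesium bromide 6 (not isolated)
Conditions: 5, Mg, THF, rt; then 4, THF, −10 °C → rt; aq. NH4Cl
Reagents that add atoms: magnesium ([Mg]; retained only in intermediate 6)
Why: Grignard addition to a Weinreb amide stops at the chelated tetrahedral intermediate and should release the ketone on work-up (Weinreb ketone synthesis).

Step 4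
Reactants: 7 6-methyl-1-[1-(phenylsulfonyl)-1H-indol-3-yl]hept-5-en-2-one
Product: 9 7-methyl-1,1-bis(methylsulfanyl)-2-[1-(phenylsulfonyl)-1H-indol-3-yl]octa-1,6-dien-3-one, via disodium enedithiolate 8 (not isolated)
Conditions: NaH (2.2 equiv), CS2, THF/DMF, 0 °C; then MeI (2.2 equiv), 0 °C → rt
Reagents that add atoms: carbon disulfide (S=C=S); iodomethane (CI); sodium hydride ([Na+].[H-]; sodium only in intermediate 8)
Why: The indolyl-methylene, the more acidic α-position, should be deprotonated twice and trapped by CS2, and double S-methylation of the enedithiolate gives the α-oxo ketene dithioacetal (ketene dithioacetal synthesis from an active-methylene ketone).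

Step 5
Reactants: 9 7-methyl-1,1-bis(methylsulfanyl)-2-[1-(phenylsulfonyl)-1H-indol-3-yl]octa-1,6-dien-3-one
Product: 10 1-methoxy-7-methyl-1-(methylsulfanyl)-2-[1-(phenylsulfonyl)-1H-indol-3-yl]octa-1,6-dien-3-one (E/Z mixture)
Conditions: NaOMe (1.1 equiv), MeOH/THF, 0 °C → rt; aq. NH4Cl
Reagents that add atoms: sodium methoxide ([Na+].[O-]C)
Why: Methoxide should add to the β-carbon of the push–pull alkene and expel methanethiolate, the better leaving group (vinylic addition–elimination), one equivalent giving the mixed O,S-acetal.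

Step 6
Reactants: 11 1-(1H-indol-3-yl)ethan-1-one
Product: 12 1-[1-(phenylsulfonyl)-1H-indol-3-yl]ethan-1-one
Conditions: PhSO2Cl, 50% aq. NaOH, Bu4NHSO4 (cat.), CH2Cl2, rt
Reagents that add atoms: benzenesulfonyl chloride (O=S(=O)(Cl)c1ccccc1)
Why: N-sulfonylation (sulfonamide formation) should remove the acidic N–H and the vinylogous-amide character, so that the methyl ketone enolises cleanly and its carbonyl stays electrophilic.

Step 7
Reactants: 12 1-[1-(phenylsulfonyl)-1H-indol-3-yl]ethan-1-one; 10 1-methoxy-7-methyl-1-(methylsulfanyl)-2-[1-(phenylsulfonyl)-1H-indol-3-yl]octa-1,6-dien-3-one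
Product: 15 3-methoxy-6-(3-methylbut-2-en-1-yl)-2,5-bis[1-(phenylsulfonyl)-1H-indol-3-yl]phenol, via potassium enolate 13 (not isolated), via open-chain enedione 14 (not isolated)
Conditions: 12, KN(SiMe3)2 (2.4 equiv), THF, −78 °C; then 10, −78 °C → rt, then 65 °C; aq. NH4Cl
Reagents that add atoms: potassium bis(trimethylsilyl)amide ([K+].C[Si](C)(C)[N-][Si](C)(C)C; potassium only in intermediate 13)
Why: The enolate 13 should add through its methylene carbon (future C4) to the acetal carbon C3 of 10, and the resulting enolate expels methanethiolate rather than methoxide, so the methoxy group stays on C3 (vinylic addition–elimination). The dienolate of 14 then closes the ring by attack of the C6 methylene (alpha to C1=O) on the C5 carbonyl of the acylindole, a six-membered (enolendo)-exo-trig aldol addition; loss of water and enolisation of the cyclohexadienone give the phenoxide of 15, with aromatisation as the driving force. The closest known reactions are the addition–elimination of methyl ketone enolates to α-oxo ketene dithioacetals and the base-mediated aldol aromatisation of 1,3,5-tricarbonyl chains (a Robinson-type benzannulation). No stereocentre is formed. The step needs chemoselectivity in the leaving group, secured by thiolate being the better nucleofuge, and in the ring closure, secured because 12 has one enolisable site and the C6 carbanion of 14 finds only the C5 carbonyl within reach of a six-membered ring. The N-sulfonyl groups keep that carbonyl electrophilic and both nitrogens non-acidic.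

Step 8
Reactants: 15 3-methoxy-6-(3-methylbut-2-en-1-yl)-2,5-bis[1-(phenylsulfonyl)-1H-indol-3-yl]phenol
Product: 16 2,5-di(1H-indol-3-yl)-3-methoxy-6-(3-methylbut-2-en-1-yl)phenol
Conditions: KOH, MeOH/THF/H2O, 65 °C, argon
Reagents that add atoms: none
Why: Hydroxide should attack sulfur of both N-sulfonylindoles and free the two N–H groups (sulfonamide hydrolysis), with argon preventing premature aerial oxidation of the electron-rich phenoxide.

Step 9
Reactants: 16 2,5-di(1H-indol-3-yl)-3-methoxy-6-(3-methylbut-2-en-1-yl)phenol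
Product: 17 2,5-di(1H-indol-3-yl)-3-methoxy-6-(3-methylbut-2-en-1-yl)cyclohexa-2,5-diene-1,4-dione
Conditions: (KSO3)2NO (Fremy's salt, 2.5 equiv), KH2PO4 buffer, acetone/H2O, rt
Reagents that add atoms: potassium nitrosodisulfonate ([K+].[K+].[O-]S(=O)(=O)N([O])S(=O)(=O)[O-])
Why: In the Teuber oxidation the nitroxyl radical abstracts the phenolic hydrogen and a second equivalent delivers oxygen to the free para position C4, which should give the para-quinone with the C3 methoxy group untouched.

**Compound list**

1 | 2-(1H-indol-3-yl)acetic acid | OC(=O)Cc1c[nH]c2ccccc12 | starting material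
2 | 1-(1H-indol-3-ylacetyl)-1H-imidazole (acyl imidazolide, formed in the flask) | O=C(Cc1c[nH]c2ccccc12)n1ccnc1 | intermediate
3 | N-methoxy-N-methyl-2-(1H-indol-3-yl)acetamide | CON(C)C(=O)Cc1c[nH]c2ccccc12 | intermediate
4 | N-methoxy-N-methyl-2-[1-(phenylsulfonyl)-1H-indol-3-yl]acetamide | CON(C)C(=O)Cc1cn(S(=O)(=O)c2ccccc2)c2ccccc12 | intermediate
5 | 5-bromo-2-methylpent-2-ene | CC(C)=CCCBr | starting material
6 | (4-methylpent-3-en-1-yl)magnesium bromide (homoprenylmagnesium bromide, formed in the flask) | CC(C)=CCC[Mg]Br | intermediate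
7 | 6-methyl-1-[1-(phenylsulfonyl)-1H-indol-3-yl]hept-5-en-2-one | CC(C)=CCCC(=O)Cc1cn(S(=O)(=O)c2ccccc2)c2ccccc12 | intermediate
8 | disodium 7-methyl-3-oxo-2-[1-(phenylsulfonyl)-1H-indol-3-yl]octa-1,6-diene-1,1-bis(thiolate) (formed in the flask) | [Na+].[Na+].[S-]C([S-])=C(C(=O)CCC=C(C)C)c1cn(S(=O)(=O)c2ccccc2)c2ccccc12 | intermediate
9 | 7-methyl-1,1-bis(methylsulfanyl)-2-[1-(phenylsulfonyl)-1H-indol-3-yl]octa-1,6-dien-3-one | CSC(SC)=C(C(=O)CCC=C(C)C)c1cn(S(=O)(=O)c2ccccc2)c2ccccc12 | intermediate
10 | 1-methoxy-7-methyl-1-(methylsulfanyl)-2-[1-(phenylsulfonyl)-1H-indol-3-yl]octa-1,6-dien-3-one (mixture of 1E and 1Z isomers) | COC(SC)=C(C(=O)CCC=C(C)C)c1cn(S(=O)(=O)c2ccccc2)c2ccccc12 | intermediate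
11 | 1-(1H-indol-3-yl)ethan-1-one (3-acetylindole) | CC(=O)c1c[nH]c2ccccc12 | starting material
12 | 1-[1-(phenylsulfonyl)-1H-indol-3-yl]ethan-1-one | CC(=O)c1cn(S(=O)(=O)c2ccccc2)c2ccccc12 | intermediate
13 | potassium 1-[1-(phenylsulfonyl)-1H-indol-3-yl]ethen-1-olate (formed in the flask) | [K+].[O-]C(=C)c1cn(S(=O)(=O)c2ccccc2)c2ccccc12 | intermediate
14 | 3-methoxy-9-methyl-1,4-bis[1-(phenylsulfonyl)-1H-indol-3-yl]deca-3,8-diene-1,5-dione (present in the flask as its potassium dienolate; geometry at C3=C4 not fixed) | COC(CC(=O)c1cn(S(=O)(=O)c2ccccc2)c2ccccc12)=C(C(=O)CCC=C(C)C)c1cn(S(=O)(=O)c2ccccc2)c2ccccc12 | intermediate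
15 | 3-methoxy-6-(3-methylbut-2-en-1-yl)-2,5-bis[1-(phenylsulfonyl)-1H-indol-3-yl]phenol | COc1cc(-c2cn(S(=O)(=O)c3ccccc3)c3ccccc23)c(CC=C(C)C)c(O)c1-c1cn(S(=O)(=O)c2ccccc2)c2ccccc12 | intermediate
16 | 2,5-di(1H-indol-3-yl)-3-methoxy-6-(3-methylbut-2-en-1-yl)phenol | COc1cc(-c2c[nH]c3ccccc23)c(CC=C(C)C)c(O)c1-c1c[nH]c2ccccc12 | intermediate
17 | 2,5-di(1H-indol-3-yl)-3-methoxy-6-(3-methylbut-2-en-1-yl)cyclohexa-2,5-diene-1,4-dione | COC1=C(c2c[nH]c3ccccc23)C(=O)C(CC=C(C)C)=C(c2c[nH]c3ccccc23)C1=O | target

**Step count.** Total: 9 steps. Longest linear sequence: 8 steps (steps 1–5, 7, 8 and 9 from 1); step 6 is the one-step side branch.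

**Steps most likely to fail, with fallbacks**

1. Step 7. The cascade may stall at the delocalised potassium dienolate of 14, giving addition–elimination without ring closure. The addition may also be slow at the tetrasubstituted push–pull double bond. The released thiolate may strip the N-sulfonyl group from the acylindole half before ring closure and so deactivate the C5 carbonyl. The fallback sets out from 10 and 12 and returns at 15. The addition–elimination is run alone (KN(SiMe3)2, THF, −78 → 0 °C, cold AcOH quench) and the open-chain enedione 14 is isolated. It is converted with TMSOTf/Et3N (CH2Cl2, 0 °C) into the bis(trimethylsilyl) trienol ether F1. Heating F1 (toluene, 110 °C) should bring about a thermal 6π-electrocyclisation that forms the C5–C6 bond; loss of trimethylsilanol aromatises the ring and aqueous work-up cleaves the aryl silyl ether to 15. The ring closure is then pericyclic rather than an aldol reaction, and the two ring bonds are made in consecutive operations.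

2. Step 5. The exchange may not stop after one methylsulfanyl group, methoxide may cleave the acyl–vinyl bond (retro-Claisen fragmentation), or it may begin to remove the N-sulfonyl group. The fallback sets out from 7 and returns at 10 without passing through 9. The sodium enolate of 7 (NaH, THF, 0 °C) is thioacylated with O,S-dimethyl dithiocarbonate (COC(=S)SC) to give the β-oxo thionoester F2. S-Methylation of F2 (MeI, K2CO3, acetone, rt) then gives 10 directly, with the methoxy group in place from the start.

3. Step 9. Over-oxidation of the two electron-rich indole rings, or oxygenation away from the hindered para position, may compete with the para-oxidation of the phenol. The fallback sets out from 10 and returns at 17; it carries the C4 oxygen from the start instead of adding it last. 1-(Phenylsulfonyl)indole is acylated at C3 with methoxyacetyl chloride (AlCl3, CH2Cl2, Friedel–Crafts acylation) to give the methoxyacetyl ketone F3. F3 replaces 12 in the conditions of step 7 and should give the dimethoxyphenol F4. KOH (MeOH/THF/H2O, 65 °C) frees the indoles to give F5. The para-methoxyphenol F5 is then oxidised under much milder conditions (PhI(OAc)2, MeCN/H2O, 0 °C, oxidative demethylation) to 17, with loss of the C4 methyl group as methanol.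

**Further compounds**

F1 | step 7 | 3-methoxy-9-methyl-1,4-bis[1-(phenylsulfonyl)-1H-indol-3-yl]-1,5-bis(trimethylsilyloxy)deca-1,3,5,8-tetraene (double-bond geometry not fixed) | COC(C=C(O[Si](C)(C)C)c1cn(S(=O)(=O)c2ccccc2)c2ccccc12)=C(C(O[Si](C)(C)C)=CCC=C(C)C)c1cn(S(=O)(=O)c2ccccc2)c2ccccc12
F2 | step 5 | O-methyl 7-methyl-3-oxo-2-[1-(phenylsulfonyl)-1H-indol-3-yl]oct-6-enethioate | COC(=S)C(C(=O)CCC=C(C)C)c1cn(S(=O)(=O)c2ccccc2)c2ccccc12
F3 | step 9 | 2-methoxy-1-[1-(phenylsulfonyl)-1H-indol-3-yl]ethan-1-one | COCC(=O)c1cn(S(=O)(=O)c2ccccc2)c2ccccc12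
F4 | step 9 | 3,4-dimethoxy-6-(3-methylbut-2-en-1-yl)-2,5-bis[1-(phenylsulfonyl)-1H-indol-3-yl]phenol | COc1c(OC)c(-c2cn(S(=O)(=O)c3ccccc3)c3ccccc23)c(CC=C(C)C)c(O)c1-c1cn(S(=O)(=O)c2ccccc2)c2ccccc12
F5 | step 9 | 2,5-di(1H-indol-3-yl)-3,4-dimethoxy-6-(3-methylbut-2-en-1-yl)phenol | COc1c(OC)c(-c2c[nH]c3ccccc23)c(CC=C(C)C)c(O)c1-c1c[nH]c2ccccc12
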